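(The earlier runs and the new flask were computed with constants of no real substance; noise was put on by code.)

The noon run is this very flask, followed to 25.0 h, so before any fit you can read it with a pencil.

- noon: substrate 0.050 M; catalyst 0.11 mol%; the very flask that is asked about, followed so far
- flask: substrate 0.050 M; catalyst 0.11 mol%; time 8.0 d

noon run (percent of the substrate charged)

| time / h | isomer of the product / % | target / % |
|---|---|---|
| 3.00 | 57.0 | 27.5 |
| 8.00 | 75.4 | 14.9 |
| 15.0 | 77.8 | 13.2 |
| 25.0 | 78.7 | 12.8 |

(readings scatter by 0.5 percentage points)

* share of isomer of the product in isomer of the product plus target at 80 s
* share of isomer of the product in isomer of the product plus target at 8.0 d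

- percent here means substrate units held: one self-condensation product counts as two
- reactions considered so far: substrate <-> target; target + catalyst <-> isomer of the product + catalyst; isomer of the product + catalyst <-> substrate + catalyst; 2 substrate -> self-condensation product

Divide each row: the odds, c(isomer of the product)/c(target). Their zero of scale is the symmetric case, odds of one, a share of 50%. The first row gives 2.07, already past that mark. The second gives 5.06, and the third 5.89. The last gives 6.15, a rise of 0.260 where the first step rose 2.99.

So the rows level off. I carry these late odds, the ratio of isomer of the product to target once the rows stop moving, as the mark of thermodynamic control. Any share follows as odds/(1+odds), so I put this flask at 86.0% at 8.0 d, reckoned from readings that scatter by 0.5 percentage points and provided the odds stay as they stood in the last row.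

The early end is kinetic control, and 80 s lies far ahead of the first row. Going back the odds fall, so I expect them below one there, with target ahead, and I give no figure.

The forecast says 22% and 86.5%, in its words “At 8 d, the catalysed isomer–target equilibrium should hold at about 86%”.

The flask gives 28.0% at 80 s and 86.1% at 8.0 d.

    substrate ⇌ target (K = 1.85, k = 1.39 h⁻¹)
    target + catalyst ⇌ isomer of the product + catalyst, rate k2*[catalyst]*[target] forward; the back reaction follows from the equilibrium constant (K = 6.17, k = 3650 L mol⁻¹ h⁻¹)
    isomer of the product + catalyst ⇌ substrate + catalyst, rate k3*[catalyst]*[isomer of the product] forward; the back reaction follows from the equilibrium constant (k = 849 L mol⁻¹ h⁻¹)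
    2 substrate → self-condensation product (k = 0.628 L mol⁻¹ h⁻¹)

In this flask the odds are 0.389 at 80 s, pass one at 0.0592 d, earlier than the first row, and reach 6.19 at 8.0 d. At that time the half-life of target by the forward rate of the step to isomer of the product alone is 0.14 d, short against 8.0 d, and summed over the run that step's backward turnover is 95% of its forward one. The neighbour flask with 0.044 mol% of catalyst stands at 13.5% at 80 s, yet at 8.0 d it shows 86.1%, close to the 86.0% that the odds gave.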